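Numbering: ring A = C1, C2, C3 (OH), C4 (Me2), C5, C10; ring B = C5 to C10, with C8–Me and C9(Me)–C11H2–aryl.
Retrosynthesis: remove the two aryl MOM groups and the formyl group, then open ring A at C1=C10 and at C3–C4 in one [3+3] cut (isopropylidene ketone + 3-nitropropyl phosphonium salt), then cut C9–C11 (enolate benzylation) and C8–CH3 (conjugate addition).
Enabling feature: C10 (sp2) and C4 (CMe2) are both bonded to C5, so ring B can carry C10 as a ketone and C4 as the beta-carbon of the exocyclic enone C10(=O)–C5=C4Me2; a C1–C2–C3 unit nucleophilic at both ends (C3 nitronate, C1 ylide) adds at C4 and olefinates C10.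
Forward order: ring B from 2-methylcyclohex-2-enone with the arene attached at C9, then ring A by the annulation, then Nef reaction, C3 reduction, ester reduction, formylation and deprotection.
Stereochemistry: C8 by ligand-controlled Cu-catalysed conjugate addition; C9 by alkylation anti to the C8 methyl; C5 by thermodynamic control next to the C10 ketone during the annulation; C3 by catalyst-controlled (CBS) reduction.

Key step: step 7

Remark: 20 is written as the open hydroxy aldehyde of the target; equilibration with its lactol form is assumed not to affect the route.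
Remark: the phosphoramidite ligand in step 3 is taken as the enantiomer that gives the (3R)-enolate 5; its descriptor is an assumption.

Step 1
Reactants: 1 methyl 3,5-dihydroxy-4-methylbenzoate
Product: 2 methyl 3,5-bis(methoxymethoxy)-4-methylbenzoate
Conditions: MOMCl (2.5 equiv), i-Pr2NEt (3 equiv), CH2Cl2, 0 °C to rt
Reagents that add atoms: chloromethyl methyl ether, COCCl
Why: Double O-alkylation of the phenols (Williamson-type acetal formation) should give MOM ethers that withstand the later bases, hydrides and organolithiums and act as ortho-directing groups in step 11.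

Step 2
Reactants: 2 methyl 3,5-bis(methoxymethoxy)-4-methylbenzoate
Product: 3 methyl 4-(bromomethyl)-3,5-bis(methoxymethoxy)benzoate
Conditions: NBS (1.05 equiv), AIBN (5 mol %), PhCF3, 85 °C
Reagents that add atoms: N-bromosuccinimide, O=C1CCC(=O)N1Br
Why: Wohl–Ziegler bromination should occur at the only benzylic C–H position, the radical chain in a non-polar solvent being favoured over ionic ring bromination of the ester-deactivated arene.

Step 3
Reactants: 4 2-methylcyclohex-2-en-1-one; 3 methyl 4-(bromomethyl)-3,5-bis(methoxymethoxy)benzoate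
Product: 6 methyl 4-{[(1S,2R)-1,2-dimethyl-6-oxocyclohexyl]methyl}-3,5-bis(methoxymethoxy)benzoate, via dimethylaluminium enolate 5 (not isolated)
Conditions: Me3Al (1.3 equiv), Cu(O2CC4H3S) (copper thiophene-2-carboxylate, 2 mol %), (R,S,S)-binaphthyl bis(1-phenylethyl)phosphoramidite (4 mol %), Et2O, −30 °C; then MeLi (1.3 equiv), THF/DMPU; then 3 (1.1 equiv), −30 to 0 °C
Reagents that add atoms: trimethylaluminium, C[Al](C)C
Why: Cu-catalysed asymmetric conjugate addition sets C8 under ligand control, and the enolate (activated as its aluminate) should be benzylated on the face anti to the new C8 methyl, which sets quaternary C9 with the two methyls cis (conjugate addition–enolate alkylation).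

Step 4
Reactants: 6 methyl 4-{[(1S,2R)-1,2-dimethyl-6-oxocyclohexyl]methyl}-3,5-bis(methoxymethoxy)benzoate; 7 acetone
Product: 8 methyl 4-{[(1S,6R)-3-(2-hydroxypropan-2-yl)-1,6-dimethyl-2-oxocyclohexyl]methyl}-3,5-bis(methoxymethoxy)benzoate (both epimers at the aldol-bearing ring carbon)
Conditions: LiN(i-Pr)2 (1.1 equiv), THF, −78 °C; 7 (3 equiv), −78 °C; AcOH, −78 °C
Reagents that add atoms: none
Why: Only the C5 side of the C10 ketone is enolisable because C9 is quaternary, so a single lithium enolate forms and its aldol addition to acetone attaches C4 with both methyl groups (directed aldol reaction).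

Step 5
Reactants: 8 methyl 4-{[(1S,6R)-3-(2-hydroxypropan-2-yl)-1,6-dimethyl-2-oxocyclohexyl]methyl}-3,5-bis(methoxymethoxy)benzoate
Product: 10 methyl 4-{[(1S,6R)-1,6-dimethyl-2-oxo-3-(propan-2-ylidene)cyclohexyl]methyl}-3,5-bis(methoxymethoxy)benzoate, via tertiary mesylate 9 (not isolated)
Conditions: MsCl (2 equiv), Et3N (3 equiv), CH2Cl2, 0 °C; then DBU (3 equiv), rt
Reagents that add atoms: none
Why: Sulfene-type mesylation of the tertiary alcohol and E1cB elimination through the ketone enolate should give the conjugated tetrasubstituted enone, DBU converging any isopropenyl isomer to it.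

Step 6
Reactants: 11 nitromethane; 12 ethenyl(triphenyl)phosphonium bromide
Product: 13 (3-nitropropyl)triphenylphosphonium bromide
Conditions: 11 as solvent (large excess), Et3N (10 mol %), rt; precipitation with Et2O
Reagents that add atoms: none
Why: The nitronate of nitromethane should add to the vinylphosphonium salt (Michael-type addition) and the ylide so formed is protonated by the excess nitromethane, which also suppresses a second addition.

Step 7
Reactants: 10 methyl 4-{[(1S,6R)-1,6-dimethyl-2-oxo-3-(propan-2-ylidene)cyclohexyl]methyl}-3,5-bis(methoxymethoxy)benzoate; 13 (3-nitropropyl)triphenylphosphonium bromide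
Product: 15 methyl 4-{[(1S,2R,4aR)-1,2,5,5-tetramethyl-6-nitro-1,2,3,4,4a,5,6,7-octahydronaphthalen-1-yl]methyl}-3,5-bis(methoxymethoxy)benzoate (both epimers at the nitro-bearing carbon), via phosphonium nitronate Michael adduct 14 (not isolated)
Conditions: 13 (1.2 equiv), KOt-Bu (1.2 equiv), THF/DMSO, 0 °C to rt; then KOt-Bu (1.3 equiv), rt to 50 °C; AcOH
Reagents that add atoms: none
Why: Proposed new method: the first equivalent of base removes the most acidic proton of 13 (alpha to nitro) and the nitronate carbon C3 adds to C4, the beta-carbon of the s-cis-locked exocyclic enone of 10 (Michael addition, the adduct being held as the more stable nitronate 14), after which the second equivalent deprotonates alpha to phosphorus and the non-stabilised ylide carbon C1 attacks the C10 ketone in an intramolecular Wittig olefination that can only give the endocyclic C1=C10 alkene. The closest known reaction types are the Michael–Wittig [3+3] cyclohexadiene annulation of allylidenephosphoranes with enones, the vinylphosphonium cyclo-olefination and nitronate additions to beta,beta-dimethyl enones; new is one reagent with two carbanionic sites of graded acidity used in sequence. Ring A closes by 6-exo-trig attack of the ylide on the carbonyl carbon, giving an oxaphosphetane spiro-fused at C10 that loses Ph3P=O. C5 is set thermodynamically, because the ketone alpha-centre epimerises through its enolate under the basic conditions so that the bulky C4 side chain is equatorial, cis to the C9 benzyl group and trans to the axial C9 methyl, before the irreversible olefination fixes it; C3 is formed as an epimer mixture that step 8 erases. The step needs Michael addition before ylide formation and 1,4- over 1,2-attack, and both are secured by the pKa gap between the nitro and phosphonium alpha-protons, the softness of the nitronate and the shielding of the C10 carbonyl by quaternary C9.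

Step 8
Reactants: 15 methyl 4-{[(1S,2R,4aR)-1,2,5,5-tetramethyl-6-nitro-1,2,3,4,4a,5,6,7-octahydronaphthalen-1-yl]methyl}-3,5-bis(methoxymethoxy)benzoate
Product: 16 methyl 4-{[(1S,2R,4aR)-1,2,5,5-tetramethyl-6-oxo-1,2,3,4,4a,5,6,7-octahydronaphthalen-1-yl]methyl}-3,5-bis(methoxymethoxy)benzoate
Conditions: NaOMe (1.2 equiv), MeOH, 0 °C; then aq. TiCl3 (4 equiv), NH4OAc buffer (pH 5–6), THF/H2O, rt
Reagents that add atoms: water, O
Why: Reductive Nef reaction: the nitronate is reduced by TiCl3 to the imine, which hydrolyses to the C3 ketone under buffered conditions that should leave the MOM ethers, the ester and the non-conjugated C1=C10 alkene untouched.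

Step 9
Reactants: 16 methyl 4-{[(1S,2R,4aR)-1,2,5,5-tetramethyl-6-oxo-1,2,3,4,4a,5,6,7-octahydronaphthalen-1-yl]methyl}-3,5-bis(methoxymethoxy)benzoate
Product: 17 methyl 4-{[(1S,2R,4aR,6R)-6-hydroxy-1,2,5,5-tetramethyl-1,2,3,4,4a,5,6,7-octahydronaphthalen-1-yl]methyl}-3,5-bis(methoxymethoxy)benzoate
Conditions: (S)-2-methyl-CBS-oxazaborolidine (20 mol %), catecholborane (1.8 equiv), toluene, −78 to −40 °C; then MeOH, aq. NaHCO3
Reagents that add atoms: none
Why: CBS reduction: the (S)-oxazaborolidine should distinguish quaternary C4 (large) from the C2 methylene (small) and deliver hydride under catalyst control to give the (3R) axial alcohol cis to H-5, while catecholborane at low temperature spares the alkene and the ester.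

Step 10
Reactants: 17 methyl 4-{[(1S,2R,4aR,6R)-6-hydroxy-1,2,5,5-tetramethyl-1,2,3,4,4a,5,6,7-octahydronaphthalen-1-yl]methyl}-3,5-bis(methoxymethoxy)benzoate
Product: 18 [4-{[(1S,2R,4aR,6R)-6-hydroxy-1,2,5,5-tetramethyl-1,2,3,4,4a,5,6,7-octahydronaphthalen-1-yl]methyl}-3,5-bis(methoxymethoxy)phenyl]methanol
Conditions: LiAlH4 (2 equiv), THF, 0 °C; aq. sodium potassium tartrate
Reagents that add atoms: none
Why: Hydride reduction of the benzoate ester to the benzylic alcohol, with MOM ethers and the trisubstituted alkene inert to LiAlH4.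

Step 11
Reactants: 18 [4-{[(1S,2R,4aR,6R)-6-hydroxy-1,2,5,5-tetramethyl-1,2,3,4,4a,5,6,7-octahydronaphthalen-1-yl]methyl}-3,5-bis(methoxymethoxy)phenyl]methanol
Product: 19 3-{[(1S,2R,4aR,6R)-6-hydroxy-1,2,5,5-tetramethyl-1,2,3,4,4a,5,6,7-octahydronaphthalen-1-yl]methyl}-6-(hydroxymethyl)-2,4-bis(methoxymethoxy)benzaldehyde
Conditions: n-BuLi (3.3 equiv), TMEDA (3.3 equiv), THF, −20 to 0 °C; DMF (6 equiv), −78 °C to rt; H2O
Reagents that add atoms: N,N-dimethylformamide, CN(C)C=O
Why: Directed ortho-metalation: after both hydroxyls are deprotonated, lithiation should occur at the ring position flanked by an OMOM group and the CH2OLi group (the two open positions are equivalent by local symmetry), and DMF then formylates the aryllithium.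

Step 12
Reactants: 19 3-{[(1S,2R,4aR,6R)-6-hydroxy-1,2,5,5-tetramethyl-1,2,3,4,4a,5,6,7-octahydronaphthalen-1-yl]methyl}-6-(hydroxymethyl)-2,4-bis(methoxymethoxy)benzaldehyde
Product: 20 2,4-dihydroxy-3-{[(1S,2R,4aR,6R)-6-hydroxy-1,2,5,5-tetramethyl-1,2,3,4,4a,5,6,7-octahydronaphthalen-1-yl]methyl}-6-(hydroxymethyl)benzaldehyde
Conditions: 2 M aq. HCl, THF, rt to 40 °C
Reagents that add atoms: none
Why: Acid-catalysed acetal hydrolysis of the two aryl MOM ethers under dilute acid, mild enough that the trisubstituted alkene and the homoallylic alcohol should survive.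

Compound list
1 | methyl 3,5-dihydroxy-4-methylbenzoate | COC(=O)c1cc(O)c(C)c(O)c1 | starting material
2 | methyl 3,5-bis(methoxymethoxy)-4-methylbenzoate | COC(=O)c1cc(OCOC)c(C)c(OCOC)c1 | intermediate
3 | methyl 4-(bromomethyl)-3,5-bis(methoxymethoxy)benzoate | COC(=O)c1cc(OCOC)c(CBr)c(OCOC)c1 | intermediate
4 | 2-methylcyclohex-2-en-1-one | CC1=CCCCC1=O | starting material
5 | dimethylaluminium (3R)-2,3-dimethylcyclohex-1-en-1-olate | C[C@@H]1CCCC(O[Al](C)C)=C1C | intermediate
6 | methyl 4-{[(1S,2R)-1,2-dimethyl-6-oxocyclohexyl]methyl}-3,5-bis(methoxymethoxy)benzoate | C[C@@H]1CCCC(=O)[C@@]1(C)Cc1c(OCOC)cc(C(=O)OC)cc1OCOC | intermediate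
7 | acetone | CC(C)=O | starting material
8 | methyl 4-{[(1S,6R)-3-(2-hydroxypropan-2-yl)-1,6-dimethyl-2-oxocyclohexyl]methyl}-3,5-bis(methoxymethoxy)benzoate, both epimers at the aldol-bearing ring carbon | C[C@@H]1CCC(C(C)(C)O)C(=O)[C@@]1(C)Cc1c(OCOC)cc(C(=O)OC)cc1OCOC | intermediate
9 | methyl 4-{[(1S,6R)-3-[2-(methanesulfonyloxy)propan-2-yl]-1,6-dimethyl-2-oxocyclohexyl]methyl}-3,5-bis(methoxymethoxy)benzoate | C[C@@H]1CCC(C(C)(C)OS(C)(=O)=O)C(=O)[C@@]1(C)Cc1c(OCOC)cc(C(=O)OC)cc1OCOC | intermediate
10 | methyl 4-{[(1S,6R)-1,6-dimethyl-2-oxo-3-(propan-2-ylidene)cyclohexyl]methyl}-3,5-bis(methoxymethoxy)benzoate | C[C@@H]1CCC(=C(C)C)C(=O)[C@@]1(C)Cc1c(OCOC)cc(C(=O)OC)cc1OCOC | intermediate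
11 | nitromethane | C[N+](=O)[O-] | starting material
12 | ethenyl(triphenyl)phosphonium bromide | C=C[P+](c1ccccc1)(c1ccccc1)c1ccccc1.[Br-] | starting material
13 | (3-nitropropyl)triphenylphosphonium bromide | [O-][N+](=O)CCC[P+](c1ccccc1)(c1ccccc1)c1ccccc1.[Br-] | intermediate
14 | inner salt (phosphonium nitronate) of methyl 4-({(1S,3S,6R)-1,6-dimethyl-3-[2-methyl-3-nitro-5-(triphenylphosphonio)pentan-2-yl]-2-oxocyclohexyl}methyl)-3,5-bis(methoxymethoxy)benzoate, deprotonated at the nitro-bearing carbon | C[C@@H]1CC[C@@H](C(C)(C)C(CC[P+](c2ccccc2)(c2ccccc2)c2ccccc2)=[N+]([O-])[O-])C(=O)[C@@]1(C)Cc1c(OCOC)cc(C(=O)OC)cc1OCOC | intermediate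
15 | methyl 4-{[(1S,2R,4aR)-1,2,5,5-tetramethyl-6-nitro-1,2,3,4,4a,5,6,7-octahydronaphthalen-1-yl]methyl}-3,5-bis(methoxymethoxy)benzoate, both epimers at the nitro-bearing carbon | C[C@@H]1CC[C@@H]2C(=CCC([N+](=O)[O-])C2(C)C)[C@@]1(C)Cc1c(OCOC)cc(C(=O)OC)cc1OCOC | intermediate
16 | methyl 4-{[(1S,2R,4aR)-1,2,5,5-tetramethyl-6-oxo-1,2,3,4,4a,5,6,7-octahydronaphthalen-1-yl]methyl}-3,5-bis(methoxymethoxy)benzoate | C[C@@H]1CC[C@@H]2C(=CCC(=O)C2(C)C)[C@@]1(C)Cc1c(OCOC)cc(C(=O)OC)cc1OCOC | intermediate
17 | methyl 4-{[(1S,2R,4aR,6R)-6-hydroxy-1,2,5,5-tetramethyl-1,2,3,4,4a,5,6,7-octahydronaphthalen-1-yl]methyl}-3,5-bis(methoxymethoxy)benzoate | C[C@@H]1CC[C@@H]2C(=CC[C@@H](O)C2(C)C)[C@@]1(C)Cc1c(OCOC)cc(C(=O)OC)cc1OCOC | intermediate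
18 | [4-{[(1S,2R,4aR,6R)-6-hydroxy-1,2,5,5-tetramethyl-1,2,3,4,4a,5,6,7-octahydronaphthalen-1-yl]methyl}-3,5-bis(methoxymethoxy)phenyl]methanol | C[C@@H]1CC[C@@H]2C(=CC[C@@H](O)C2(C)C)[C@@]1(C)Cc1c(OCOC)cc(CO)cc1OCOC | intermediate
19 | 3-{[(1S,2R,4aR,6R)-6-hydroxy-1,2,5,5-tetramethyl-1,2,3,4,4a,5,6,7-octahydronaphthalen-1-yl]methyl}-6-(hydroxymethyl)-2,4-bis(methoxymethoxy)benzaldehyde | C[C@@H]1CC[C@@H]2C(=CC[C@@H](O)C2(C)C)[C@@]1(C)Cc1c(OCOC)cc(CO)c(C=O)c1OCOC | intermediate
20 | 2,4-dihydroxy-3-{[(1S,2R,4aR,6R)-6-hydroxy-1,2,5,5-tetramethyl-1,2,3,4,4a,5,6,7-octahydronaphthalen-1-yl]methyl}-6-(hydroxymethyl)benzaldehyde | C[C@@H]1CC[C@@H]2C(=CC[C@@H](O)C2(C)C)[C@@]1(C)Cc1c(O)cc(CO)c(C=O)c1O | target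

Total step count: 12. Longest linear sequence: 11 steps (from 1 through steps 1–5 and 7–12); step 6 is a one-step side branch.

Steps most likely to fail

Step 7 (proposed new method). What may go wrong: retro-Michael loss of the hindered nitronate adduct before olefination, enolisation instead of olefination at the crowded C10 ketone, or attack of the nitronate oxygen on phosphorus. Fallback with known chemistry, starting from 10: conjugate addition of nitromethane 11 (DBU, MeCN, rt; nitro-Michael addition to a beta,beta-dimethyl enone, with the ketone alpha-centre equilibrating as in the main route) should give the gamma-nitro ketone F1. Its nitronate (KOt-Bu, THF/DMSO) then adds to the vinylphosphonium salt 12, and the ylide so formed closes onto the C10 ketone by intramolecular Wittig reaction (vinylphosphonium cyclo-olefination). Ring A is then closed at C2–C3 and C1=C10 instead, and the sequence comes back to the route at 15.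

Step 9. What may go wrong: poor facial selectivity, since catalyst control has to override the substrate's preference for hydride delivery to the more open face syn to H-5 (anti to the pseudo-axial C4 methyl). Fallback, starting from 16: NaBH4 in MeOH at 0 °C should give mainly the C3-epimeric equatorial alcohol F2. Mitsunobu reaction (4-nitrobenzoic acid, PPh3, DIAD, toluene) inverts C3 to the 4-nitrobenzoate F3, and K2CO3 in MeOH removes the nitrobenzoate while leaving the methyl benzoate unchanged, returning to the route at 17. This inversion next to the quaternary C4 is itself likely to be sluggish and to compete with elimination.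

Step 11. What may go wrong: lateral lithiation at a benzylic position or over-lithiation instead of clean mono ortho-metalation of the dialkoxide. Fallback, starting from 18: 2 M aq. HCl in THF removes both MOM groups to give the resorcinol F4, and magnesium-mediated ortho-formylation of the free phenol (MgCl2, Et3N, paraformaldehyde, MeCN, reflux; Casnati–Skattebøl formylation) at one of the two equivalent positions ortho to a phenolic hydroxyl returns directly to 20.

Further compounds
F1 | step 7 | methyl 4-{[(1S,3S,6R)-1,6-dimethyl-3-(2-methyl-1-nitropropan-2-yl)-2-oxocyclohexyl]methyl}-3,5-bis(methoxymethoxy)benzoate | C[C@@H]1CC[C@@H](C(C)(C)C[N+](=O)[O-])C(=O)[C@@]1(C)Cc1c(OCOC)cc(C(=O)OC)cc1OCOC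
F2 | step 9 | methyl 4-{[(1S,2R,4aR,6S)-6-hydroxy-1,2,5,5-tetramethyl-1,2,3,4,4a,5,6,7-octahydronaphthalen-1-yl]methyl}-3,5-bis(methoxymethoxy)benzoate | C[C@@H]1CC[C@@H]2C(=CC[C@H](O)C2(C)C)[C@@]1(C)Cc1c(OCOC)cc(C(=O)OC)cc1OCOC
F3 | step 9 | methyl 3,5-bis(methoxymethoxy)-4-{[(1S,2R,4aR,6R)-1,2,5,5-tetramethyl-6-[(4-nitrobenzoyl)oxy]-1,2,3,4,4a,5,6,7-octahydronaphthalen-1-yl]methyl}benzoate | C[C@@H]1CC[C@@H]2C(=CC[C@@H](OC(=O)c3ccc(cc3)[N+](=O)[O-])C2(C)C)[C@@]1(C)Cc1c(OCOC)cc(C(=O)OC)cc1OCOC
F4 | step 11 | 2-{[(1S,2R,4aR,6R)-6-hydroxy-1,2,5,5-tetramethyl-1,2,3,4,4a,5,6,7-octahydronaphthalen-1-yl]methyl}-5-(hydroxymethyl)benzene-1,3-diol | C[C@@H]1CC[C@@H]2C(=CC[C@@H](O)C2(C)C)[C@@]1(C)Cc1c(O)cc(CO)cc1O
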